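## Structural features

Broussonol A is a flavonol: a 4H-chromen-4-one (rings A and C) with hydroxyls at C3, C5 and C7, joined through C2 to ring B. Ring B is fused across C4'–C5' to a 2,2-dimethyl-2H-pyran (ring D, oxygen on C4') and keeps a free 3'-hydroxyl. The molecule has no stereocentre; its only sp3 carbons are the gem-dimethyl carbon of ring D and the quaternary carbon of the 1,1-dimethylallyl group on C8. Three groups are fragile. The terminal alkene sits next to the 7-hydroxyl, and acid can close a dihydrofuran there. The styrene-like alkene of ring D is sensitive to acid and to electrophilic oxidants. The 3-hydroxy-4-pyranone on a phloroglucinol ring oxidises in base and air. Hydrogenolysis, strong acid and late oxidants are therefore excluded. The real difficulty is regiochemical: the quaternary carbon must be bonded to C8 and not to C6, two positions of ring A that differ only in their relation to the pyranone, and ring C must then close through the oxygen beside that carbon. The key step exploits the acetophenone stage, where ring A still has a mirror plane through C1 and C4 and the carbons that become C6 and C8 are one and the same by symmetry. Ring B with ring D is a separate problem, solved on a small protocatechuate ester.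

## Logic of the disconnections

21 to 20. The four O–CH2 acetal bonds are cut. One protecting group that tolerates base, heat and peracid and leaves without hydrogenation covers all four hydroxyls, so the last step is a single deprotection. The forward step needs acid mild enough to spare both alkenes.

20 to 18. The O1–C2 and C2–C3 bonds of ring C are cut, which is a Baker–Venkataraman acyl transfer followed by cyclodehydration and passes through 19. Ring C disappears and an aryl ester remains. The forward step requires that the acylated oxygen of ring A is the one next to the quaternary carbon.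

18 to 10 and 17. The ester C–O bond is cut, which divides the molecule into a ring A ketone and a ring B/D acid of similar size. The forward step must acylate a shielded, hydrogen-bonded phenol.

10 to 9 to 6. The α-O–CH2 acetal bond and then the α C–O bond of the ketone are cut. The C3 oxygen is placed at the acetyl stage because oxidative closure of a chalcone with a 6'-oxygen tends to give aurones. The forward oxidation must prefer the enol derivative over the vinyl group and the electron-rich ring.

6 to 5. Two aryl O–CH2 bonds are cut. The forward step must leave free exactly the hydroxyl between the acetyl group and the quaternary carbon.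

5 to 3. The aryl–C(CH3)2 bond is cut as the retron of an aromatic Claisen shift, and the quaternary carbon returns to an O-prenyl group. The gain is a symmetric ether in which no choice between ortho carbons exists. 3 keeps both chelated hydroxyls free, because protection would add nothing to the symmetry and would later have to be removed from the most hindered oxygen. The forward step must stop at the phenol.

3 to 1 and 2. The O–CH2 bond is cut, leaving two commercial materials. The forward alkylation must go to the one non-chelated oxygen.

17 to 16 to 15. The ester O–CH3 bond and the phenol O–CH2 acetal bond are cut, which are simple adjustments of functional groups. The forward steps need base-stable protection and a gentle acidification.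

15 to 13. The aryl–CH bond of ring D is cut (the O–C(CH3)2 bond is broken and re-formed in the forward cascade). Ring D becomes an aryl propargyl ether. The only free ortho carbon of 13 is the correct one, because the other carries the hydroxyl.

13 to 11 and 12. The O–C(CH3)2 bond is cut, leaving two commercial materials. The forward step must alkylate the hydroxyl para to the ester and not its neighbour.

## Other disconnections considered

Alternative 1: Ring D is cut last, at the bond from C5' to the alkene carbon. The forward step heats the 4'-O-(2-methylbut-3-yn-2-yl) ether A1 of the protected flavonol. A propargyl Claisen shift, a hydrogen shift and an oxa-6π closure would give A2, which has the structure of 20. In its favour, the ring D alkene would not have to pass through the coupling and acyl transfer steps, and the ring B acid is simpler. The outcome is as unambiguous as in step 7, since C3' is substituted, and the mechanistic footing and step count are equal to the chosen plan because the same two operations are only moved. Against it, it does not address the C8 versus C6 question, so it would still need a separate solution for ring A. It also applies about 190 °C to the most advanced intermediate with four acetals, and it carries a terminal alkyne through strong base. The chosen plan runs the same cascade on an inexpensive ester, so the risk sits earlier.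

Alternative 2: Ring A is cut at C8–C8a and C6–C7. The forward step heats the cyclobutenone A3 with the siloxyalkyne A4. Ring opening to a vinylketene, [2+2] addition, a second ring opening and a 6π closure would give the phenol A5. In its favour, the quaternary carbon is bonded to its ring carbon before the ring exists. The three oxygens also emerge chemically distinct (free hydroxyl, silyl ether, ethyl ether), and on this point it is better than the chosen plan, which relies on steric differentiation in step 3. Against it, A4 is not commercial and needs ynolate chemistry of several steps. A5 lacks the C4 carbon, so an acylation must choose between two activated ring positions. The ethyl ether at O5 must be cleaved by a Lewis acid in the presence of both alkenes. The tertiary substituent on the alkyne may also slow the [2+2] step. The sequence is several steps longer than the two steps that lead from 1 to 5.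

Alternative 3: The C3–C4 bond is cut. The lithium enolate of the ring B ketone A7 attacks the lactone carbonyl of the benzodioxinone A6 and acetone is lost. The product is A8, which has the structure of 19. In its favour, it is convergent, it needs no ester of a hindered phenol, and the phenoxide is released exactly at O1; on these points it is better than steps 10 and 11. The end game from A8 is the same as from 19. Against it, A6 must already carry the C8 quaternary carbon. A Claisen shift on a prenyl ether of a benzodioxinone has no mirror plane, so the C6/C8 problem that symmetry removes in the chosen plan returns. The carbonyl of A6 is also flanked by an acetal oxygen and is deactivated. The α-oxygenation is only moved to A7, and making the dioxinone adds steps, so the count is equal at best.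

Key step: step 2

Assumption: 1 is used as the dried, anhydrous material; the target is achiral, so no stereodescriptor is needed anywhere.

## Route

Step 1
Reactants: 1 2,4,6-trihydroxyacetophenone; 2 prenyl bromide (1-bromo-3-methylbut-2-ene)
Product: 3 1-[2,6-dihydroxy-4-(3-methylbut-2-enyloxy)phenyl]ethanone
Conditions: K2CO3 (1.0 equiv), acetone, reflux
Reagents that add atoms: none
Why: Williamson O-alkylation. The 4-hydroxyl is the only one not hydrogen-bonded to the acetyl carbonyl and is the most acidic, so one equivalent of weak base should form its phenoxide first, and the aprotic solvent favours O- over C-alkylation.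

Step 2
Reactants: 3 1-[2,6-dihydroxy-4-(3-methylbut-2-enyloxy)phenyl]ethanone
Product: 5 1-[2,4,6-trihydroxy-3-(2-methylbut-3-en-2-yl)phenyl]ethanone, via ortho-dienone 4 (not isolated)
Conditions: PhNEt2, 190 °C, argon
Reagents that add atoms: none
Why: Aromatic Claisen rearrangement of an aryl prenyl ether: in a concerted, suprafacial [3,3] shift through a chair-like six-membered transition state the O–CH2 bond of 3 breaks while the ring carbon ortho to the ether oxygen bonds to the dimethyl-substituted alkene terminus, so the allyl unit arrives inverted as C(CH3)2–CH=CH2. The first product is the ortho-dienone 4, whose sp3 ring carbon is only a transient racemic centre; enolisation restores the aromatic ring and gives achiral 5, so no stereocentre has to be controlled. The closest known reaction type is the thermal conversion of aryl 3,3-dimethylallyl ethers into ortho-(1,1-dimethylallyl)phenols. No ring is closed and one skeletal bond, the future C8–C(quaternary) bond, is made. Site selectivity does not depend on reagent control: 3 has a mirror plane through C1 and C4, so the two ortho carbons are equivalent, and the para carbon carries the acetyl group, which prevents a second shift to a linear prenyl isomer. The selectivity that is needed is chemoselectivity, stopping at the phenol: the hydroxyls flanking the new alkene could add to it and the side chain could scramble by an abnormal Claisen path, so a neutral, weakly basic, oxygen-free medium and the shortest heating that consumes 3 are chosen. Both chelated hydroxyls of 3 are left free on purpose, since the symmetry is the asset and any group on them would later have to leave the most hindered oxygen.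

Step 3
Reactants: 5 1-[2,4,6-trihydroxy-3-(2-methylbut-3-en-2-yl)phenyl]ethanone
Product: 6 1-[2-hydroxy-4,6-bis(methoxymethoxy)-3-(2-methylbut-3-en-2-yl)phenyl]ethanone
Conditions: MOMCl (2.2 equiv), iPr2NEt, CH2Cl2, 0 °C to rt
Reagents that add atoms: chloromethyl methyl ether, COCCl
Why: SN2 O-alkylation (acetal formation). The non-chelated 4-hydroxyl should react first; of the two chelated hydroxyls, the one between the acetyl group and the quaternary carbon is buttressed on both sides and should remain free when the reagent is limited.

Step 4
Reactants: 6 1-[2-hydroxy-4,6-bis(methoxymethoxy)-3-(2-methylbut-3-en-2-yl)phenyl]ethanone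
Product: 9 2-hydroxy-1-[2-hydroxy-4,6-bis(methoxymethoxy)-3-(2-methylbut-3-en-2-yl)phenyl]ethanone, via bis-silyl enol ether 7 (not isolated), via silyloxy ketone 8 (not isolated)
Conditions: LiN(SiMe3)2 (2.5 equiv), Me3SiCl, THF, −78 to 0 °C; mCPBA (1.05 equiv), NaHCO3, CH2Cl2, −20 °C; citric acid (aq), THF, 0 °C
Reagents that add atoms: meta-chloroperbenzoic acid, OOC(=O)c1cccc(Cl)c1
Why: Rubottom oxidation. The silyl enol ether is far more nucleophilic than the monosubstituted vinyl group, so one equivalent of buffered peracid should epoxidise it alone; silyl migration gives 8, and mild aqueous acid removes both silyl groups without touching the acetals.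

Step 5
Reactants: 9 2-hydroxy-1-[2-hydroxy-4,6-bis(methoxymethoxy)-3-(2-methylbut-3-en-2-yl)phenyl]ethanone
Product: 10 1-[2-hydroxy-4,6-bis(methoxymethoxy)-3-(2-methylbut-3-en-2-yl)phenyl]-2-(methoxymethoxy)ethanone
Conditions: MOMCl (1.1 equiv), iPr2NEt, CH2Cl2, 0 °C
Reagents that add atoms: chloromethyl methyl ether, COCCl
Why: SN2 O-alkylation of the unhindered primary hydroxyl; the remaining phenol is the one expected to resist the same reagent in step 3.

Step 6
Reactants: 11 methyl 3,4-dihydroxybenzoate; 12 3-chloro-3-methylbut-1-yne
Product: 13 methyl 3-hydroxy-4-[(2-methylbut-3-yn-2-yl)oxy]benzoate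
Conditions: K2CO3 (1.1 equiv), KI (cat.), DMF, 65 °C, argon
Reagents that add atoms: none
Why: O-propargylation of a phenoxide with a tertiary propargylic chloride by the ionising pathway typical of this reagent. The hydroxyl para to the ester is the more acidic, so limited base should direct the ether to O4.

Step 7
Reactants: 13 methyl 3-hydroxy-4-[(2-methylbut-3-yn-2-yl)oxy]benzoate
Product: 15 methyl 8-hydroxy-2,2-dimethyl-2H-chromene-6-carboxylate, via allenylphenol 14 (not isolated)
Conditions: PhNEt2, 190 °C, argon
Reagents that add atoms: none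
Why: Aryl propargyl ether Claisen rearrangement to 14, then a 1,5-hydrogen shift and oxa-6π electrocyclisation, the standard thermal chromene synthesis. Only one ortho carbon is free, because the other bears the hydroxyl, so a single ring fusion is possible.

Step 8
Reactants: 15 methyl 8-hydroxy-2,2-dimethyl-2H-chromene-6-carboxylate
Product: 16 methyl 8-(methoxymethoxy)-2,2-dimethyl-2H-chromene-6-carboxylate
Conditions: MOMCl, iPr2NEt, CH2Cl2, 0 °C to rt
Reagents that add atoms: chloromethyl methyl ether, COCCl
Why: Routine methoxymethylation of an unhindered phenol; the ester and the chromene alkene are inert to it.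

Step 9
Reactants: 16 methyl 8-(methoxymethoxy)-2,2-dimethyl-2H-chromene-6-carboxylate
Product: 17 8-(methoxymethoxy)-2,2-dimethyl-2H-chromene-6-carboxylic acid
Conditions: LiOH, THF/MeOH/H2O, 40 °C; then HCl (1 M) to pH 4, 0 °C
Reagents that add atoms: lithium hydroxide, [Li+].[OH-] (supplies the carboxyl oxygen)
Why: Ester saponification. The acetal and the chromene are stable to base, and the cold, brief acidification to pH 4 should not cleave the acetal.

Step 10
Reactants: 10 1-[2-hydroxy-4,6-bis(methoxymethoxy)-3-(2-methylbut-3-en-2-yl)phenyl]-2-(methoxymethoxy)ethanone; 17 8-(methoxymethoxy)-2,2-dimethyl-2H-chromene-6-carboxylic acid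
Product: 18 2-[2-(methoxymethoxy)acetyl]-3,5-bis(methoxymethoxy)-6-(2-methylbut-3-en-2-yl)phenyl 8-(methoxymethoxy)-2,2-dimethyl-2H-chromene-6-carboxylate
Conditions: EDC·HCl, DMAP (1.5 equiv), CH2Cl2, rt
Reagents that add atoms: none
Why: Steglich esterification through the acylpyridinium ion. The phenol is the only free hydroxyl of 10, and carbodiimide activation replaces an acid chloride, whose preparation would release HCl and endanger the acetals and the chromene.

Step 11
Reactants: 18 2-[2-(methoxymethoxy)acetyl]-3,5-bis(methoxymethoxy)-6-(2-methylbut-3-en-2-yl)phenyl 8-(methoxymethoxy)-2,2-dimethyl-2H-chromene-6-carboxylate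
Product: 20 3,5,7-tris(methoxymethoxy)-2-[8-(methoxymethoxy)-2,2-dimethyl-2H-chromen-6-yl]-8-(2-methylbut-3-en-2-yl)-4H-chromen-4-one, via diketone 19 (not isolated)
Conditions: K2CO3, Bu4NBr, toluene, 90 °C
Reagents that add atoms: none
Why: Baker–Venkataraman rearrangement: the α-alkoxy enolate attacks the neighbouring aryl ester, and the aroyl group moves from oxygen to carbon to give 19. The freed phenoxide then adds to the aryl ketone (6-exo-trig) and water is lost to form ring C; since that oxygen lies next to the quaternary carbon, the side chain ends up at C8.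

Step 12
Reactants: 20 3,5,7-tris(methoxymethoxy)-2-[8-(methoxymethoxy)-2,2-dimethyl-2H-chromen-6-yl]-8-(2-methylbut-3-en-2-yl)-4H-chromen-4-one
Product: 21 Broussonol A, 3,5,7-trihydroxy-2-(8-hydroxy-2,2-dimethyl-2H-chromen-6-yl)-8-(2-methylbut-3-en-2-yl)-4H-chromen-4-one
Conditions: HCl (3 M aq), MeOH/THF, 45 °C
Reagents that add atoms: none
Why: Acid-catalysed acetal exchange with methanol removes all four methoxymethyl groups. Moderate temperature and monitoring are meant to end the reaction before the 7-hydroxyl can add to the adjacent alkene or the ring D alkene is hydrated.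

## Compound list

1 | 2,4,6-trihydroxyacetophenone | CC(=O)c1c(O)cc(O)cc1O | starting material
2 | prenyl bromide (1-bromo-3-methylbut-2-ene) | CC(C)=CCBr | starting material
3 | 1-[2,6-dihydroxy-4-(3-methylbut-2-enyloxy)phenyl]ethanone | CC(=O)c1c(O)cc(OCC=C(C)C)cc1O | intermediate
4 | 4-acetyl-3,5-dihydroxy-6-(2-methylbut-3-en-2-yl)cyclohexa-2,4-dien-1-one (racemic, transient) | CC(=O)C1=C(O)C(C(C)(C)C=C)C(=O)C=C1O | intermediate
5 | 1-[2,4,6-trihydroxy-3-(2-methylbut-3-en-2-yl)phenyl]ethanone | CC(=O)c1c(O)cc(O)c(C(C)(C)C=C)c1O | intermediate
6 | 1-[2-hydroxy-4,6-bis(methoxymethoxy)-3-(2-methylbut-3-en-2-yl)phenyl]ethanone | CC(=O)c1c(OCOC)cc(OCOC)c(C(C)(C)C=C)c1O | intermediate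
7 | {1-[4,6-bis(methoxymethoxy)-3-(2-methylbut-3-en-2-yl)-2-(trimethylsilyloxy)phenyl]ethenyloxy}trimethylsilane | C=C(O[Si](C)(C)C)c1c(OCOC)cc(OCOC)c(C(C)(C)C=C)c1O[Si](C)(C)C | intermediate
8 | 1-[4,6-bis(methoxymethoxy)-3-(2-methylbut-3-en-2-yl)-2-(trimethylsilyloxy)phenyl]-2-(trimethylsilyloxy)ethanone | C[Si](C)(C)OCC(=O)c1c(OCOC)cc(OCOC)c(C(C)(C)C=C)c1O[Si](C)(C)C | intermediate
9 | 2-hydroxy-1-[2-hydroxy-4,6-bis(methoxymethoxy)-3-(2-methylbut-3-en-2-yl)phenyl]ethanone | OCC(=O)c1c(OCOC)cc(OCOC)c(C(C)(C)C=C)c1O | intermediate
10 | 1-[2-hydroxy-4,6-bis(methoxymethoxy)-3-(2-methylbut-3-en-2-yl)phenyl]-2-(methoxymethoxy)ethanone | COCOCC(=O)c1c(OCOC)cc(OCOC)c(C(C)(C)C=C)c1O | intermediate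
11 | methyl 3,4-dihydroxybenzoate | COC(=O)c1ccc(O)c(O)c1 | starting material
12 | 3-chloro-3-methylbut-1-yne | CC(C)(Cl)C#C | starting material
13 | methyl 3-hydroxy-4-[(2-methylbut-3-yn-2-yl)oxy]benzoate | COC(=O)c1ccc(OC(C)(C)C#C)c(O)c1 | intermediate
14 | methyl 3,4-dihydroxy-5-(3-methylbuta-1,2-dien-1-yl)benzoate | COC(=O)c1cc(O)c(O)c(C=C=C(C)C)c1 | intermediate
15 | methyl 8-hydroxy-2,2-dimethyl-2H-chromene-6-carboxylate | COC(=O)c1cc(O)c2OC(C)(C)C=Cc2c1 | intermediate
16 | methyl 8-(methoxymethoxy)-2,2-dimethyl-2H-chromene-6-carboxylate | COCOc1cc(C(=O)OC)cc2C=CC(C)(C)Oc12 | intermediate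
17 | 8-(methoxymethoxy)-2,2-dimethyl-2H-chromene-6-carboxylic acid | COCOc1cc(C(=O)O)cc2C=CC(C)(C)Oc12 | intermediate
18 | 2-[2-(methoxymethoxy)acetyl]-3,5-bis(methoxymethoxy)-6-(2-methylbut-3-en-2-yl)phenyl 8-(methoxymethoxy)-2,2-dimethyl-2H-chromene-6-carboxylate | COCOCC(=O)c1c(OCOC)cc(OCOC)c(C(C)(C)C=C)c1OC(=O)c1cc(OCOC)c2OC(C)(C)C=Cc2c1 | intermediate
19 | 1-[2-hydroxy-4,6-bis(methoxymethoxy)-3-(2-methylbut-3-en-2-yl)phenyl]-2-(methoxymethoxy)-3-[8-(methoxymethoxy)-2,2-dimethyl-2H-chromen-6-yl]propane-1,3-dione (keto form, racemic and enolisable at C2) | C=CC(C)(C)c1c(O)c(C(=O)C(OCOC)C(=O)c2cc(OCOC)c3OC(C)(C)C=Cc3c2)c(OCOC)cc1OCOC | intermediate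
20 | 3,5,7-tris(methoxymethoxy)-2-[8-(methoxymethoxy)-2,2-dimethyl-2H-chromen-6-yl]-8-(2-methylbut-3-en-2-yl)-4H-chromen-4-one | C=CC(C)(C)c1c(OCOC)cc(OCOC)c2c(=O)c(OCOC)c(-c3cc(OCOC)c4OC(C)(C)C=Cc4c3)oc12 | intermediate
21 | Broussonol A, 3,5,7-trihydroxy-2-(8-hydroxy-2,2-dimethyl-2H-chromen-6-yl)-8-(2-methylbut-3-en-2-yl)-4H-chromen-4-one | C=CC(C)(C)c1c(O)cc(O)c2c(=O)c(O)c(-c3cc(O)c4c(c3)C=CC(C)(C)O4)oc12 | target

## Step count and least certain steps

Total: 12 steps. Longest linear sequence: 8 steps (steps 1–5 and 10–12, from 1). The ring B/D branch is 4 steps (steps 6–9) before the convergence.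

Step 2 (key step). The most likely failure is onward reaction of the rearranged phenol at 190 °C: ring closure of a flanking hydroxyl onto the new alkene, abnormal Claisen scrambling of the side chain, or ether cleavage with loss of the five-carbon unit. The fallback sets out from 3 and returns at 5. 3 would be acetylated (Ac2O, pyridine) to 2-acetyl-5-(3-methylbut-2-enyloxy)-1,3-phenylene diacetate F1. F1 would be rearranged in PhNEt2 with Ac2O and NaOAc present, so that the new phenol is trapped as it forms, to give 2-acetyl-4-(2-methylbut-3-en-2-yl)benzene-1,3,5-triyl triacetate F2. Methanolysis (K2CO3, MeOH, rt) would then release 5. No free hydroxyl is present next to the alkene while the mixture is hot.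

Step 3. The most likely failure is loss of site control between the two chelated hydroxyls, or over-alkylation, which would later misdirect the closure of ring C. The fallback sets out from 5 and returns at 6. All three hydroxyls would be protected (NaH, MOMCl, DMF) to give 1-[2,4,6-tris(methoxymethoxy)-3-(2-methylbut-3-en-2-yl)phenyl]ethanone F3. One acetal ortho to the carbonyl would then be removed with catalytic HCl in MeOH at 0 °C. The acetal between the acetyl group and the quaternary carbon is twisted out of the ring plane and is the most strained, so it should leave first, and the selection would be made by a cleavage and not by an alkylation.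

Step 4. The most likely failures are incomplete enol silylation, competing epoxidation of the vinyl group or oxidation of the electron-rich ring, and acetal loss caused by the acid by-product. The fallback sets out from 6 and returns at 21; it installs the C3 oxygen after ring C exists.
- 6 would be esterified with 17 (EDC·HCl, DMAP) to 2-acetyl-3,5-bis(methoxymethoxy)-6-(2-methylbut-3-en-2-yl)phenyl 8-(methoxymethoxy)-2,2-dimethyl-2H-chromene-6-carboxylate F4.
- Baker–Venkataraman transfer (K2CO3, Bu4NBr, toluene) would give 1-[2-hydroxy-4,6-bis(methoxymethoxy)-3-(2-methylbut-3-en-2-yl)phenyl]-3-[8-(methoxymethoxy)-2,2-dimethyl-2H-chromen-6-yl]propane-1,3-dione F5.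
- Cyclodehydration (NaOAc, AcOH, 80 °C) would give 5,7-bis(methoxymethoxy)-2-[8-(methoxymethoxy)-2,2-dimethyl-2H-chromen-6-yl]-8-(2-methylbut-3-en-2-yl)-4H-chromen-4-one F6.
- Deprotonation at C3 (LiN(iPr)2, THF, −78 °C) and trapping with B(OMe)3 would give dimethyl {5,7-bis(methoxymethoxy)-2-[8-(methoxymethoxy)-2,2-dimethyl-2H-chromen-6-yl]-8-(2-methylbut-3-en-2-yl)-4-oxo-4H-chromen-3-yl}boronate F7, used without isolation.
- Oxidation with H2O2/AcOH would give 3-hydroxy-5,7-bis(methoxymethoxy)-2-[8-(methoxymethoxy)-2,2-dimethyl-2H-chromen-6-yl]-8-(2-methylbut-3-en-2-yl)-4H-chromen-4-one F8.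
- Methanolic HCl as in step 12 would then give 21.

Step 10. The most likely failure is slow acyl transfer to the shielded, hydrogen-bonded phenol, with rearrangement of the activated acid to an N-acylurea. The fallback sets out from 10 and 17 and returns at 19. 17 would be activated with 1,1'-carbonyldiimidazole to 1H-imidazol-1-yl[8-(methoxymethoxy)-2,2-dimethyl-2H-chromen-6-yl]methanone F9. 10 would be converted with LiN(SiMe3)2 (3.2 equiv, THF, −78 °C) into its phenoxide–enolate dianion and acylated at carbon by F9. This crossed Claisen condensation forms 19 directly, and the conditions of step 11 then close ring C to 20.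

Step 12. The most likely failure is acid-promoted addition of the freed 7-hydroxyl across the neighbouring alkene, or hydration of the ring D alkene, before the last acetal is cleaved. The fallback sets out from 20 and returns at 21. The acetals would be exchanged for silyl ethers under anhydrous conditions (Me3SiBr, 4 Å sieves, CH2Cl2, −30 °C) to give 2-[2,2-dimethyl-8-(trimethylsilyloxy)-2H-chromen-6-yl]-8-(2-methylbut-3-en-2-yl)-3,5,7-tris(trimethylsilyloxy)-4H-chromen-4-one F10. The silyl ethers would then be hydrolysed with NaHCO3 in aqueous MeOH, so the phenols are freed only in a neutral medium.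

## Further compounds

F1 | step 2 | 2-acetyl-5-(3-methylbut-2-enyloxy)-1,3-phenylene diacetate | CC(=O)Oc1cc(OCC=C(C)C)cc(OC(C)=O)c1C(C)=O
F2 | step 2 | 2-acetyl-4-(2-methylbut-3-en-2-yl)benzene-1,3,5-triyl triacetate | CC(=O)Oc1cc(OC(C)=O)c(C(C)(C)C=C)c(OC(C)=O)c1C(C)=O
F3 | step 3 | 1-[2,4,6-tris(methoxymethoxy)-3-(2-methylbut-3-en-2-yl)phenyl]ethanone | CC(=O)c1c(OCOC)cc(OCOC)c(C(C)(C)C=C)c1OCOC
F4 | step 4 | 2-acetyl-3,5-bis(methoxymethoxy)-6-(2-methylbut-3-en-2-yl)phenyl 8-(methoxymethoxy)-2,2-dimethyl-2H-chromene-6-carboxylate | CC(=O)c1c(OCOC)cc(OCOC)c(C(C)(C)C=C)c1OC(=O)c1cc(OCOC)c2OC(C)(C)C=Cc2c1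
F5 | step 4 | 1-[2-hydroxy-4,6-bis(methoxymethoxy)-3-(2-methylbut-3-en-2-yl)phenyl]-3-[8-(methoxymethoxy)-2,2-dimethyl-2H-chromen-6-yl]propane-1,3-dione | C=CC(C)(C)c1c(O)c(C(=O)CC(=O)c2cc(OCOC)c3OC(C)(C)C=Cc3c2)c(OCOC)cc1OCOC
F6 | step 4 | 5,7-bis(methoxymethoxy)-2-[8-(methoxymethoxy)-2,2-dimethyl-2H-chromen-6-yl]-8-(2-methylbut-3-en-2-yl)-4H-chromen-4-one | C=CC(C)(C)c1c(OCOC)cc(OCOC)c2c(=O)cc(-c3cc(OCOC)c4OC(C)(C)C=Cc4c3)oc12
F7 | step 4 | dimethyl {5,7-bis(methoxymethoxy)-2-[8-(methoxymethoxy)-2,2-dimethyl-2H-chromen-6-yl]-8-(2-methylbut-3-en-2-yl)-4-oxo-4H-chromen-3-yl}boronate | C=CC(C)(C)c1c(OCOC)cc(OCOC)c2c(=O)c(B(OC)OC)c(-c3cc(OCOC)c4OC(C)(C)C=Cc4c3)oc12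
F8 | step 4 | 3-hydroxy-5,7-bis(methoxymethoxy)-2-[8-(methoxymethoxy)-2,2-dimethyl-2H-chromen-6-yl]-8-(2-methylbut-3-en-2-yl)-4H-chromen-4-one | C=CC(C)(C)c1c(OCOC)cc(OCOC)c2c(=O)c(O)c(-c3cc(OCOC)c4OC(C)(C)C=Cc4c3)oc12
F9 | step 10 | 1H-imidazol-1-yl[8-(methoxymethoxy)-2,2-dimethyl-2H-chromen-6-yl]methanone | COCOc1cc(C(=O)n2ccnc2)cc2C=CC(C)(C)Oc12
F10 | step 12 | 2-[2,2-dimethyl-8-(trimethylsilyloxy)-2H-chromen-6-yl]-8-(2-methylbut-3-en-2-yl)-3,5,7-tris(trimethylsilyloxy)-4H-chromen-4-one | C=CC(C)(C)c1c(O[Si](C)(C)C)cc(O[Si](C)(C)C)c2c(=O)c(O[Si](C)(C)C)c(-c3cc(O[Si](C)(C)C)c4OC(C)(C)C=Cc4c3)oc12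
A1 | alternative 1 | 3,5,7-tris(methoxymethoxy)-2-{3-(methoxymethoxy)-4-[(2-methylbut-3-yn-2-yl)oxy]phenyl}-8-(2-methylbut-3-en-2-yl)-4H-chromen-4-one | C=CC(C)(C)c1c(OCOC)cc(OCOC)c2c(=O)c(OCOC)c(-c3ccc(OC(C)(C)C#C)c(OCOC)c3)oc12
A2 | alternative 1 | Broussonol A tetrakis(methoxymethyl) ether | C=CC(C)(C)c1c(OCOC)cc(OCOC)c2c(=O)c(OCOC)c(-c3cc(OCOC)c4OC(C)(C)C=Cc4c3)oc12
A3 | alternative 2 | 3-ethoxycyclobut-2-en-1-one | CCOC1=CC(=O)C1
A4 | alternative 2 | [(3,3-dimethylpent-4-en-1-yn-1-yl)oxy]triisopropylsilane | C=CC(C)(C)C#CO[Si](C(C)C)(C(C)C)C(C)C
A5 | alternative 2 | 5-ethoxy-2-(2-methylbut-3-en-2-yl)-3-(triisopropylsilyloxy)phenol | C=CC(C)(C)c1c(O)cc(OCC)cc1O[Si](C(C)C)(C(C)C)C(C)C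
A6 | alternative 3 | 5,7-bis(methoxymethoxy)-2,2-dimethyl-8-(2-methylbut-3-en-2-yl)-4H-1,3-benzodioxin-4-one | C=CC(C)(C)c1c(OCOC)cc(OCOC)c2C(=O)OC(C)(C)Oc12
A7 | alternative 3 | 2-(methoxymethoxy)-1-[8-(methoxymethoxy)-2,2-dimethyl-2H-chromen-6-yl]ethanone | COCOCC(=O)c1cc(OCOC)c2OC(C)(C)C=Cc2c1
A8 | alternative 3 | 1-[2-hydroxy-4,6-bis(methoxymethoxy)-3-(2-methylbut-3-en-2-yl)phenyl]-2-(methoxymethoxy)-3-[8-(methoxymethoxy)-2,2-dimethyl-2H-chromen-6-yl]propane-1,3-dione (racemic, enolisable) | C=CC(C)(C)c1c(O)c(C(=O)C(OCOC)C(=O)c2cc(OCOC)c3OC(C)(C)C=Cc3c2)c(OCOC)cc1OCOC
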